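**Retrosynthetic overview**
1. 21 ⇒ retro transannular aldol (C1–C5) ⇒ ten-membered 5,10-dione 20 ⇒ retro oxidative cleavage ⇒ C5=C10 octalin 19. Forward, both happen in one flask as the last step.
2. 19 ⇒ retro epoxide-initiated cation–olefin closure of ring A (through the C10 cation) ⇒ epoxy cyclohexene 18.
3. 18 ⇒ Shi epoxidation, furan-to-butenolide oxidation, enol triflate/Kumada coupling ⇒ ring B ketone 8 + homoprenyl bromide 9.
4. 8 ⇒ asymmetric conjugate methylation/enolate methylation (sets C8 and C9) ⇒ enone 5 ⇒ 2-iodocyclohexenone 3 + 3-vinylfuran 2.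
5. Ring order: ring B is bought; ring A forms in step 7; the ten-membered ring and then the five- and seven-membered rings form in step 8.

Assumption: terpenoid (halimane) numbering C1–C20 is used for ring atoms, and the natural product is taken to arise from the 3β-hydroxy-halima-5(10),13-diene butenolide 19 by cleavage of C5=C10 and aldol closure of C1 onto C5.

**Step 1**
Reactants: 1 furan-3-carbaldehyde
Product: 2 3-ethenylfuran
Conditions: MePPh3Br, n-BuLi, THF, 0 °C → rt; flash-distilled and used as a THF solution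
Reagents that add atoms: methyltriphenylphosphonium bromide, C[P+](c1ccccc1)(c1ccccc1)c1ccccc1.[Br-]
Why: Wittig methylenation of an unhindered heteroaryl aldehyde with the non-stabilised ylide; no stereocentre is formed.

**Step 2**
Reactants: 2 3-ethenylfuran; 3 2-iodocyclohex-2-en-1-one
Product: 5 2-[2-(furan-3-yl)ethyl]cyclohex-2-en-1-one, via alkylborane 4 (not isolated)
Conditions: 9-BBN, THF, 0 °C → rt; then 3, PdCl2(dppf) (5 mol %), AsPh3 (5 mol %), Cs2CO3, DMF/H2O, rt
Reagents that add atoms: none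
Why: 9-BBN adds anti-Markovnikov to the vinyl group and the B-alkyl borane undergoes B-alkyl Suzuki–Miyaura coupling with the α-iodoenone under mild base, which leaves enone and furan intact; no stereocentre.

**Step 3**
Reactants: 5 2-[2-(furan-3-yl)ethyl]cyclohex-2-en-1-one
Product: 8 (2R,3R)-2-[2-(furan-3-yl)ethyl]-2,3-dimethylcyclohexan-1-one, via aluminium enolate 6 (not isolated), via lithium aluminate enolate 7 (not isolated)
Conditions: AlMe3, copper thiophene-2-carboxylate Cu(O2CC4H3S) (2 mol %), binaphthol/bis(1-phenylethyl)amine phosphoramidite (4 mol %, antipode that gives the 3R centre), Et2O, −30 °C; then MeLi, THF; MeI, DMPU, −30 °C → rt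
Reagents that add atoms: trimethylaluminium, C[Al](C)C; iodomethane, CI
Why: Copper-catalysed asymmetric conjugate addition of AlMe3 to the 2-substituted enone sets C8 (R) under ligand control, and the regiodefined enolate, activated as its lithium aluminate, is C-methylated anti to the new C8 methyl (held pseudoaxial by A1,2 strain), so C9 (R) forms with the two methyls trans and the side chain cis to the C8 methyl.

**Step 4**
Reactants: 8 (2R,3R)-2-[2-(furan-3-yl)ethyl]-2,3-dimethylcyclohexan-1-one; 9 5-bromo-2-methylpent-2-ene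
Product: 13 3-{2-[(1R,6R)-1,6-dimethyl-2-(4-methylpent-3-en-1-yl)cyclohex-2-en-1-yl]ethyl}furan, via potassium enolate 10 (not isolated), via enol triflate 11 (not isolated), via Grignard reagent 12 (not isolated)
Conditions: KN(SiMe3)2, THF, −78 °C; PhNTf2, −78 → 0 °C; then Fe(acac)3 (10 mol %), NMP, 12 (from 9, Mg, THF), −30 → 0 °C
Reagents that add atoms: none
Why: Ketone 8 has α-hydrogens only at C5, so a single enol triflate forms, and iron-catalysed Kumada coupling of alkenyl triflates with primary alkyl Grignard reagents is fast at low temperature and leaves the furan and both stereocentres untouched.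

**Step 5**
Reactants: 13 3-{2-[(1R,6R)-1,6-dimethyl-2-(4-methylpent-3-en-1-yl)cyclohex-2-en-1-yl]ethyl}furan
Product: 17 4-{2-[(1R,6R)-1,6-dimethyl-2-(4-methylpent-3-en-1-yl)cyclohex-2-en-1-yl]ethyl}furan-2(5H)-one, via furan endoperoxide 14 (not isolated), via hydroxybutenolide 15 (not isolated), via sodium hydroxy-enoate 16 (not isolated)
Conditions: O2, hν, tetraphenylporphyrin (cat.), i-Pr2NEt, CH2Cl2, −78 °C; then NaBH4, EtOH, 0 °C; 1 M HCl
Reagents that add atoms: dioxygen, O=O
Why: Singlet-oxygen [4+2] cycloaddition to the furan (far faster than the ene reaction of the trisubstituted alkenes at −78 °C) and Kornblum–DeLaMare fragmentation, in which the hindered base removes the bridgehead hydrogen remote from the side chain, give the γ-hydroxybutenolide, whose open aldehyde form is reduced by NaBH4 and relactonises on acidification to the β-substituted butenolide; stereocentres untouched.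

**Step 6**
Reactants: 17 4-{2-[(1R,6R)-1,6-dimethyl-2-(4-methylpent-3-en-1-yl)cyclohex-2-en-1-yl]ethyl}furan-2(5H)-one
Product: 18 4-{2-[(1R,6R)-2-{2-[(2S)-3,3-dimethyloxiran-2-yl]ethyl}-1,6-dimethylcyclohex-2-en-1-yl]ethyl}furan-2(5H)-one
Conditions: ent-Shi ketone (L-fructose-derived, 30 mol %), KHSO5 (as 2KHSO5·KHSO4·K2SO4, 1.3 equiv), K2CO3, Bu4NHSO4, MeCN/CH2(OMe)2, aq Na2B4O7 buffer, 0 °C
Reagents that add atoms: potassium peroxymonosulfate, [K+].OOS(=O)(=O)[O-]
Why: Shi asymmetric epoxidation, in which the chiral dioxirane epoxidises the unhindered, electron-rich isopropylidene group with catalyst control (3S) ahead of the ring alkene shielded by the adjacent quaternary C9, while the electron-poor butenolide alkene is inert.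

**Step 7**
Reactants: 18 4-{2-[(1R,6R)-2-{2-[(2S)-3,3-dimethyloxiran-2-yl]ethyl}-1,6-dimethylcyclohex-2-en-1-yl]ethyl}furan-2(5H)-one
Product: 19 4-{2-[(1R,2R,6S)-6-hydroxy-1,2,5,5-tetramethyl-1,2,3,4,5,6,7,8-octahydronaphthalen-1-yl]ethyl}furan-2(5H)-one
Conditions: BF3·OEt2 (2.5 equiv), CH2Cl2, −78 → −20 °C
Reagents that add atoms: none
Why: Biomimetic epoxide-initiated cation–olefin cyclisation in which C5 of the ring alkene attacks the activated tertiary epoxide carbon C4 (6-endo, Markovnikov), the tertiary C10 cation (the halimanyl cation of the biosynthesis) loses H-5 to give the tetrasubstituted 5(10)-ene, the expected thermodynamic outlet under BF3 (a 1(10)-ene can re-enter by protonation), and C3 keeps its C–O bond and configuration (3S).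

**Step 8**
Reactants: 19 4-{2-[(1R,2R,6S)-6-hydroxy-1,2,5,5-tetramethyl-1,2,3,4,5,6,7,8-octahydronaphthalen-1-yl]ethyl}furan-2(5H)-one
Product: 21 (2S,3aS,5R,6R,8aS)-2,8a-dihydroxy-1,1,5,6-tetramethyl-5-[2-(5-oxo-2,5-dihydrofuran-3-yl)ethyl]octahydroazulen-4(1H)-one, via seco-dione 20 (not isolated)
Conditions: O3, pyridine (3 equiv), CH2Cl2, −78 °C (Sudan Red 7B end point); N2 purge; then DBU (0.3 equiv), −78 → 0 °C
Reagents that add atoms: ozone, [O-][O+]=O
Why: Pyridine-mediated ozonolysis cleaves only the electron-rich tetrasubstituted C5=C10 bond (the butenolide alkene is far slower) to the ten-membered 5,10-dione, and base then triggers the biomimetic transannular aldol reaction of the C1 enolate (the only enolate C10=O can form) onto C5=O, which the 3-OH can activate by hydrogen bonding; because the aldol is reversible and C1 is epimerisable, the trans-fused (1S,5S) β-hydroxy ketone of the natural product, in which 5-OH can hydrogen-bond to C10=O, is expected under thermodynamic control.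

**Compound list**
1 | furan-3-carbaldehyde | O=Cc1ccoc1 | starting material
2 | 3-ethenylfuran | C=Cc1ccoc1 | intermediate
3 | 2-iodocyclohex-2-en-1-one | O=C1CCCC=C1I | starting material
4 | 9-[2-(furan-3-yl)ethyl]-9-borabicyclo[3.3.1]nonane | C(Cc1ccoc1)B1C2CCCC1CCC2 | intermediate (not isolated)
5 | 2-[2-(furan-3-yl)ethyl]cyclohex-2-en-1-one | O=C1CCCC=C1CCc1ccoc1 | intermediate
6 | dimethylaluminium (3R)-2-[2-(furan-3-yl)ethyl]-3-methylcyclohex-1-en-1-olate | C[C@@H]1CCCC(O[Al](C)C)=C1CCc1ccoc1 | intermediate (not isolated)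
7 | lithium trimethyl{[(3R)-2-[2-(furan-3-yl)ethyl]-3-methylcyclohex-1-en-1-yl]oxy}aluminate | [Li+].C[C@@H]1CCCC(O[Al-](C)(C)C)=C1CCc1ccoc1 | intermediate (not isolated)
8 | (2R,3R)-2-[2-(furan-3-yl)ethyl]-2,3-dimethylcyclohexan-1-one | C[C@@H]1CCCC(=O)[C@]1(C)CCc1ccoc1 | intermediate
9 | 5-bromo-2-methylpent-2-ene | CC(C)=CCCBr | starting material
10 | potassium (5R,6R)-6-[2-(furan-3-yl)ethyl]-5,6-dimethylcyclohex-1-en-1-olate | [K+].C[C@@H]1CCC=C([O-])[C@]1(C)CCc1ccoc1 | intermediate (not isolated)
11 | (5R,6R)-6-[2-(furan-3-yl)ethyl]-5,6-dimethylcyclohex-1-en-1-yl trifluoromethanesulfonate | C[C@@H]1CCC=C(OS(=O)(=O)C(F)(F)F)[C@]1(C)CCc1ccoc1 | intermediate (not isolated)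
12 | (4-methylpent-3-en-1-yl)magnesium bromide | CC(C)=CCC[Mg]Br | intermediate (not isolated)
13 | 3-{2-[(1R,6R)-1,6-dimethyl-2-(4-methylpent-3-en-1-yl)cyclohex-2-en-1-yl]ethyl}furan | C[C@@H]1CCC=C(CCC=C(C)C)[C@]1(C)CCc1ccoc1 | intermediate
14 | furan endoperoxide of 13 (2,3,7-trioxabicyclo[2.2.1]hept-5-ene carrying the side chain at C5; both bridgehead diastereomers) | C[C@@H]1CCC=C(CCC=C(C)C)[C@]1(C)CCC1=CC2OOC1O2 | intermediate (not isolated)
15 | 5-hydroxy-4-{2-[(1R,6R)-1,6-dimethyl-2-(4-methylpent-3-en-1-yl)cyclohex-2-en-1-yl]ethyl}furan-2(5H)-one (lactol epimers) | C[C@@H]1CCC=C(CCC=C(C)C)[C@]1(C)CCC1=CC(=O)OC1O | intermediate (not isolated)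
16 | sodium (2Z)-3-{2-[(1R,6R)-1,6-dimethyl-2-(4-methylpent-3-en-1-yl)cyclohex-2-en-1-yl]ethyl}-4-hydroxybut-2-enoate | [Na+].C[C@@H]1CCC=C(CCC=C(C)C)[C@]1(C)CC/C(CO)=C/C(=O)[O-] | intermediate (not isolated)
17 | 4-{2-[(1R,6R)-1,6-dimethyl-2-(4-methylpent-3-en-1-yl)cyclohex-2-en-1-yl]ethyl}furan-2(5H)-one | C[C@@H]1CCC=C(CCC=C(C)C)[C@]1(C)CCC1=CC(=O)OC1 | intermediate
18 | 4-{2-[(1R,6R)-2-{2-[(2S)-3,3-dimethyloxiran-2-yl]ethyl}-1,6-dimethylcyclohex-2-en-1-yl]ethyl}furan-2(5H)-one | C[C@@H]1CCC=C(CC[C@@H]2OC2(C)C)[C@]1(C)CCC1=CC(=O)OC1 | intermediate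
19 | 4-{2-[(1R,2R,6S)-6-hydroxy-1,2,5,5-tetramethyl-1,2,3,4,5,6,7,8-octahydronaphthalen-1-yl]ethyl}furan-2(5H)-one (3S,8R,9R in terpenoid numbering) | C[C@@H]1CCC2=C(CC[C@H](O)C2(C)C)[C@]1(C)CCC1=CC(=O)OC1 | intermediate
20 | 4-{2-[(1R,2R,7S)-7-hydroxy-1,2,6,6-tetramethyl-5,10-dioxocyclodecyl]ethyl}furan-2(5H)-one | C[C@@H]1CCC(=O)C(C)(C)[C@@H](O)CCC(=O)[C@]1(C)CCC1=CC(=O)OC1 | intermediate (not isolated)
21 | (2S,3aS,5R,6R,8aS)-2,8a-dihydroxy-1,1,5,6-tetramethyl-5-[2-(5-oxo-2,5-dihydrofuran-3-yl)ethyl]octahydroazulen-4(1H)-one (1S,3S,5S,8R,9R in terpenoid numbering) | C[C@@H]1CC[C@]2(O)[C@H](C[C@H](O)C2(C)C)C(=O)[C@]1(C)CCC1=CC(=O)OC1 | target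

**Totals**
Total step count: 8. Longest linear sequence: 8 steps (the Grignard reagent is made within step 4).

**Three steps most likely to fail**

Step 8 (ozonolysis/transannular aldol). The dione could close the other way (C6 onto C10), give the cis-fused epimer, dehydrate, or undergo retro-aldol opening through the free 3-hydroxy ketone. The fallback separates the events and masks O3. Setting out from 19, Et3SiCl/imidazole gives the triethylsilyl ether of 19 F1. Ozonolysis (O3, pyridine, CH2Cl2, −78 °C) then gives the isolable silylated ten-membered dione F2. This is closed in a separate, freely optimised aldol step (soft enolisation with MgBr2·OEt2/i-Pr2NEt, or equilibration with DBU) to the silylated aldol F3. HF·pyridine removes the silyl group and the route is rejoined at 21.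

Step 7 (cationic closure of ring A). The epoxide may rearrange to a ketone, the C10 cation may be trapped by the C3 oxygen as a bridged ether, or the alkene may end up at C1(10). The fallback closes the ring by a radical instead of a cation. Setting out from 18, Cp2TiCl (trivalent titanium, made from Cp2TiCl2 and Mn in THF) opens the epoxide homolytically; 6-endo closure onto C5 and β-hydride loss give the 1(10)-ene alcohol F4 (C5 epimer not assigned, the centre is erased next). Catalytic TsOH in benzene at 60 °C then moves the double bond to the tetrasubstituted position, rejoining the route at 19.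

Step 3 (asymmetric conjugate methylation with one-pot enolate methylation). The enantioselectivity on a 2-substituted enone and the alkylation of the aluminium enolate are both uncertain. The fallback sets C8 by a directed cyclopropanation. Setting out from 5, (R)-Me-CBS/BH3·SMe2 gives the allylic alcohol (1S)-2-[2-(furan-3-yl)ethyl]cyclohex-2-en-1-ol F5. Hydroxyl-directed Simmons–Smith reaction (Et2Zn, CH2I2) gives the cyclopropyl carbinol F6, and Dess–Martin oxidation gives the cyclopropyl ketone F7. Li/NH3 cleaves the exocyclic cyclopropane bond, which turns the cyclopropane CH2 into the C8 methyl and gives the regiodefined lithium enolate F8. MeI/DMPU methylates it anti to that methyl, rejoining the route at 8.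

**Further compounds**
F1 | step 8 | triethylsilyl ether of 19 | C[C@@H]1CCC2=C(CC[C@H](O[Si](CC)(CC)CC)C2(C)C)[C@]1(C)CCC1=CC(=O)OC1
F2 | step 8 | triethylsilyl ether of the ten-membered 5,10-dione | C[C@@H]1CCC(=O)C(C)(C)[C@@H](O[Si](CC)(CC)CC)CCC(=O)[C@]1(C)CCC1=CC(=O)OC1
F3 | step 8 | 3-O-triethylsilyl ether of 21 | C[C@@H]1CC[C@]2(O)[C@H](C[C@H](O[Si](CC)(CC)CC)C2(C)C)C(=O)[C@]1(C)CCC1=CC(=O)OC1
F4 | step 7 | 1(10)-ene isomer of 19 (3S,8R,9R; C5 epimer not assigned) | C[C@@H]1CCC2C(=CC[C@H](O)C2(C)C)[C@]1(C)CCC1=CC(=O)OC1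
F5 | step 3 | (1S)-2-[2-(furan-3-yl)ethyl]cyclohex-2-en-1-ol | O[C@H]1CCCC=C1CCc1ccoc1
F6 | step 3 | (1R,2S,6S)-1-[2-(furan-3-yl)ethyl]bicyclo[4.1.0]heptan-2-ol | O[C@H]1CCC[C@H]2C[C@@]12CCc1ccoc1
F7 | step 3 | (1R,6S)-1-[2-(furan-3-yl)ethyl]bicyclo[4.1.0]heptan-2-one | O=C1CCC[C@H]2C[C@@]12CCc1ccoc1
F8 | step 3 | lithium (3R)-2-[2-(furan-3-yl)ethyl]-3-methylcyclohex-1-en-1-olate | [Li+].C[C@@H]1CCCC([O-])=C1CCc1ccoc1
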